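**Plan**

- Retrosynthesis: the four O-benzyl groups, the 3-O-methyl group and the C3–O bond are removed first. Ring C is then cut at O1–C2 and C3–C4, leaving a ring-A salicylaldehyde and a ring-B β-keto sulfoxonium ylide.
- Enabling feature: C4 lies between C5 and C8a, both oxygen-bearing carbons of ring A, and ring A (C5–C8) carries no C–H. C4 can therefore be the formyl carbon of a symmetric 2,6-dihydroxybenzaldehyde whose two hydroxyls are interchangeable.
- Forward: the ring-A aldehyde is built from 2,6-dimethoxyphenol (steps 1–4) and the ring-B ylide from 2,4,5-trihydroxybenzaldehyde (steps 5–9). A Rh(III) annulation joins them and closes ring C (step 10).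
- Finish: 5-O-benzylation, C3 hydroxylation by lithiation–borylation–oxidation, O-methylation and global hydrogenolysis (steps 11–14).
- Stereochemistry: the target has no stereocentre, stereogenic axis or configured double bond, so nothing has to be set.

Key step: step 10

Remark: because the target is achiral, "single enantiomer" is read as the single constitutional isomer drawn.

**Route**

Step 1
Reactants: 1 2,6-dimethoxyphenol
Product: 2 2-(benzyloxy)-1,3-dimethoxybenzene
Conditions: BnBr (1.1 equiv), K2CO3, DMF, rt to 50 °C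
Reagents that add atoms: benzyl bromide, BrCc1ccccc1
Why: Williamson etherification of this hindered but acidic phenol under carbonate in DMF is routine and installs the later 7-O protecting group, which leaves by hydrogenolysis at the end.

Step 2
Reactants: 2 2-(benzyloxy)-1,3-dimethoxybenzene
Product: 3 3-(benzyloxy)-1,5-dibromo-2,4-dimethoxybenzene
Conditions: NBS (2.05 equiv), MeCN, 0 °C to rt, dark
Reagents that add atoms: N-bromosuccinimide, O=C1CCC(=O)N1Br
Why: Electrophilic aromatic bromination of a 1,2,3-trialkoxybenzene goes to C4 and then C6 (each ortho to one methoxy and para to the other, the twisted central ether directing only weakly), so two equivalents of NBS should give the 4,6-dibromide with the carbon between the bromines left as C–H.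

Step 3
Reactants: 3 3-(benzyloxy)-1,5-dibromo-2,4-dimethoxybenzene
Product: 4 5-(benzyloxy)-4,6-dimethoxybenzene-1,3-diol
Conditions: Pd2(dba)3 (2 mol%), t-BuXPhos (8 mol%), KOH (6 equiv), 1,4-dioxane/H2O, 100 °C, Ar; then 1 M HCl
Reagents that add atoms: potassium hydroxide, [K+].[OH-]
Why: Palladium-catalysed hydroxylation of aryl bromides with hydroxide (Buchwald-type C–O coupling with a bulky biarylphosphine) tolerates electron-rich ortho-alkoxy substrates and should exchange both bromines for hydroxyl, the benzyl and methyl ethers being inert to aqueous KOH.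

Step 4
Reactants: 4 5-(benzyloxy)-4,6-dimethoxybenzene-1,3-diol
Product: 6 4-(benzyloxy)-2,6-dihydroxy-3,5-dimethoxybenzaldehyde, via iminium chloride 5 (not isolated)
Conditions: POCl3 (1.2 equiv), DMF (3 equiv), MeCN, 0 °C to rt; then H2O, 50 °C
Reagents that add atoms: N,N-dimethylformamide, CN(C)C=O; water, O
Why: Vilsmeier–Haack formylation attacks the only ring C–H, which is ortho to both hydroxyls and para to the benzyloxy group as in the formylation of phloroglucinol, and aqueous hydrolysis of the iminium salt releases the aldehyde.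

Step 5
Reactants: 7 2,4,5-trihydroxybenzaldehyde
Product: 8 4,5-bis(benzyloxy)-2-hydroxybenzaldehyde
Conditions: BnBr (2.05 equiv), K2CO3 (2.1 equiv), degassed DMF, 0 °C to rt, Ar
Reagents that add atoms: benzyl bromide, BrCc1ccccc1
Why: Chelation-controlled Williamson alkylation: the 2-hydroxyl is hydrogen-bonded to the formyl oxygen and is the least nucleophilic, so two equivalents of benzyl bromide should etherify the 4- and 5-hydroxyls, as in the selective alkylation of 2,4- and 2,5-dihydroxybenzaldehydes.

Step 6
Reactants: 8 4,5-bis(benzyloxy)-2-hydroxybenzaldehyde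
Product: 9 4,5-bis(benzyloxy)-2-methoxybenzaldehyde
Conditions: MeI (1.5 equiv), K2CO3 (2 equiv), DMF, 40 °C
Reagents that add atoms: methyl iodide, CI
Why: With excess methyl iodide and carbonate in warm DMF the remaining chelated phenol undergoes Williamson O-methylation.

Step 7
Reactants: 9 4,5-bis(benzyloxy)-2-methoxybenzaldehyde
Product: 10 4,5-bis(benzyloxy)-2-methoxybenzoic acid
Conditions: NaClO2, NaH2PO4, 2-methyl-2-butene, t-BuOH/THF/H2O, rt
Reagents that add atoms: sodium chlorite, [Na+].[O-]Cl=O
Why: Pinnick oxidation converts the aromatic aldehyde into the acid under buffered conditions, with 2-methyl-2-butene trapping hypochlorous acid so that the electron-rich ring is not chlorinated.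

Step 8
Reactants: 10 4,5-bis(benzyloxy)-2-methoxybenzoic acid
Product: 11 4,5-bis(benzyloxy)-2-methoxybenzoyl chloride
Conditions: (COCl)2 (1.5 equiv), DMF (cat.), CH2Cl2, 0 °C to rt; evaporate, use crude
Reagents that add atoms: oxalyl chloride, O=C(Cl)C(Cl)=O
Why: Acid chloride formation with oxalyl chloride and catalytic DMF is mild enough for aryl benzyl ethers and gives a product that can be used directly after evaporation.

Step 9
Reactants: 11 4,5-bis(benzyloxy)-2-methoxybenzoyl chloride
Product: 12 1-[4,5-bis(benzyloxy)-2-methoxyphenyl]-2-[dimethyl(oxo)-λ6-sulfanylidene]ethan-1-one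
Conditions: Me3S(O)I (3 equiv), KOt-Bu (3 equiv), THF, reflux; then 11 in THF, 0 °C to rt
Reagents that add atoms: trimethylsulfoxonium iodide, C[S+](C)(C)=O.[I-]
Why: C-acylation of dimethylsulfoxonium methylide (the Corey–Chaykovsky reagent) by an acid chloride, with a second equivalent of methylide acting as base, is the standard route to β-keto sulfoxonium ylides.

Step 10
Reactants: 6 4-(benzyloxy)-2,6-dihydroxy-3,5-dimethoxybenzaldehyde; 12 1-[4,5-bis(benzyloxy)-2-methoxyphenyl]-2-[dimethyl(oxo)-λ6-sulfanylidene]ethan-1-one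
Product: 14 7-(benzyloxy)-2-[4,5-bis(benzyloxy)-2-methoxyphenyl]-5-hydroxy-6,8-dimethoxy-4H-chromen-4-one, via 1,3-diketone 13 (not isolated)
Conditions: [Cp*RhCl2]2 (4 mol%), AgSbF6 (16 mol%), NaOAc (30 mol%), PivOH (1 equiv), DCE, 80 °C, Ar; then TsOH·H2O (10 mol%), 80 °C
Reagents that add atoms: none
Why: Deprotonation of one of the two equivalent hydroxyls of 6 gives a phenoxide that binds Cp*Rh(III) and delivers it to the formyl C–H, which is cleaved by carboxylate-assisted metalation to a five-membered acyl rhodacycle; ylide 12 then coordinates through carbon, loses dimethyl sulfoxide to give a rhodium carbene, and migratory insertion of the acyl group into the carbene forms C3–C4. Protonolysis by pivalic acid releases the 2-hydroxyaryl 1,3-diketone 13 and regenerates Rh(III), so the cycle is redox-neutral and needs no external oxidant that could attack the electron-rich rings. Ring C then closes by 6-exo-trig addition of the neighbouring phenol to the ring-B carbonyl followed by acid-promoted loss of water (O1–C2). The closest known reaction type is the Rh(III)-catalysed aldehydic C–H activation/annulation of salicylaldehydes with aroyl sulfoxonium ylides to 2-arylchromones. No stereocentre is formed. The step needs chemoselectivity for the formyl C–H over aryl C–H bonds and over O–H insertion of the carbene: ring A has no C–H at all, the phenoxide holds rhodium next to the aldehyde, and because the two hydroxyls are symmetry-equivalent either one gives the same chromone with the other left as the chelated 5-OH.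

Step 11
Reactants: 14 7-(benzyloxy)-2-[4,5-bis(benzyloxy)-2-methoxyphenyl]-5-hydroxy-6,8-dimethoxy-4H-chromen-4-one
Product: 15 5,7-bis(benzyloxy)-2-[4,5-bis(benzyloxy)-2-methoxyphenyl]-6,8-dimethoxy-4H-chromen-4-one
Conditions: BnBr (1.5 equiv), K2CO3 (3 equiv), KI (cat.), DMF, 60 °C
Reagents that add atoms: benzyl bromide, BrCc1ccccc1
Why: Williamson benzylation of the chelated 5-hydroxyl needs carbonate in warm DMF with iodide catalysis, as for other 5-hydroxyflavones, and removes the acidic proton before the lithiation.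

Step 12
Reactants: 15 5,7-bis(benzyloxy)-2-[4,5-bis(benzyloxy)-2-methoxyphenyl]-6,8-dimethoxy-4H-chromen-4-one
Product: 18 5,7-bis(benzyloxy)-2-[4,5-bis(benzyloxy)-2-methoxyphenyl]-3-hydroxy-6,8-dimethoxy-4H-chromen-4-one, via 3-lithioflavone 16 (not isolated), via dimethyl boronate 17 (not isolated)
Conditions: LDA (1.5 equiv), THF, −78 °C; B(OMe)3 (3 equiv), −78 to 0 °C; AcOH, 30% H2O2, 0 °C to rt
Reagents that add atoms: hydrogen peroxide, OO
Why: Deprotonation of a 5-O-protected flavone at C3 by LDA at −78 °C, trapping of the vinyllithium with trimethyl borate and oxidative carbon-to-oxygen migration with hydrogen peroxide in acetic acid is an established flavone-to-flavonol sequence, and the aryl benzyl and methyl ethers are inert to LDA at this temperature.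

Step 13
Reactants: 18 5,7-bis(benzyloxy)-2-[4,5-bis(benzyloxy)-2-methoxyphenyl]-3-hydroxy-6,8-dimethoxy-4H-chromen-4-one
Product: 19 5,7-bis(benzyloxy)-2-[4,5-bis(benzyloxy)-2-methoxyphenyl]-3,6,8-trimethoxy-4H-chromen-4-one
Conditions: MeI (3 equiv), K2CO3 (3 equiv), DMF, rt to 40 °C
Reagents that add atoms: methyl iodide, CI
Why: Williamson O-methylation of the 3-hydroxyl, the only free hydroxyl left in the molecule, with methyl iodide and carbonate.

Step 14
Reactants: 19 5,7-bis(benzyloxy)-2-[4,5-bis(benzyloxy)-2-methoxyphenyl]-3,6,8-trimethoxy-4H-chromen-4-one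
Product: 20 5,7-dihydroxy-2-(4,5-dihydroxy-2-methoxyphenyl)-3,6,8-trimethoxy-4H-chromen-4-one (5,7,4',5'-tetrahydroxy-3,6,8,2'-tetramethoxyflavone)
Conditions: H2 (1 atm), 10% Pd/C, EtOAc/MeOH, rt
Reagents that add atoms: none
Why: Catalytic hydrogenolysis over Pd/C cleaves all four aryl benzyl ethers at room temperature and atmospheric pressure, while the chromone C2=C3 double bond, the carbonyl and the methyl ethers should be left untouched.

**Compound list**

1 | 2,6-dimethoxyphenol | COc1cccc(OC)c1O | starting material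
2 | 2-(benzyloxy)-1,3-dimethoxybenzene | COc1cccc(OC)c1OCc1ccccc1 | intermediate
3 | 3-(benzyloxy)-1,5-dibromo-2,4-dimethoxybenzene | COc1c(Br)cc(Br)c(OC)c1OCc1ccccc1 | intermediate
4 | 5-(benzyloxy)-4,6-dimethoxybenzene-1,3-diol | COc1c(O)cc(O)c(OC)c1OCc1ccccc1 | intermediate
5 | N-{[4-(benzyloxy)-2,6-dihydroxy-3,5-dimethoxyphenyl]methylidene}-N-methylmethanaminium chloride (not isolated) | C[N+](C)=Cc1c(O)c(OC)c(OCc2ccccc2)c(OC)c1O.[Cl-] | intermediate
6 | 4-(benzyloxy)-2,6-dihydroxy-3,5-dimethoxybenzaldehyde | O=Cc1c(O)c(OC)c(OCc2ccccc2)c(OC)c1O | intermediate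
7 | 2,4,5-trihydroxybenzaldehyde | O=Cc1cc(O)c(O)cc1O | starting material
8 | 4,5-bis(benzyloxy)-2-hydroxybenzaldehyde | O=Cc1cc(OCc2ccccc2)c(OCc2ccccc2)cc1O | intermediate
9 | 4,5-bis(benzyloxy)-2-methoxybenzaldehyde | COc1cc(OCc2ccccc2)c(OCc2ccccc2)cc1C=O | intermediate
10 | 4,5-bis(benzyloxy)-2-methoxybenzoic acid | COc1cc(OCc2ccccc2)c(OCc2ccccc2)cc1C(=O)O | intermediate
11 | 4,5-bis(benzyloxy)-2-methoxybenzoyl chloride | COc1cc(OCc2ccccc2)c(OCc2ccccc2)cc1C(Cl)=O | intermediate
12 | 1-[4,5-bis(benzyloxy)-2-methoxyphenyl]-2-[dimethyl(oxo)-λ6-sulfanylidene]ethan-1-one | COc1cc(OCc2ccccc2)c(OCc2ccccc2)cc1C(=O)C=S(C)(C)=O | intermediate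
13 | 1-[4-(benzyloxy)-2,6-dihydroxy-3,5-dimethoxyphenyl]-3-[4,5-bis(benzyloxy)-2-methoxyphenyl]propane-1,3-dione (not isolated) | COc1cc(OCc2ccccc2)c(OCc2ccccc2)cc1C(=O)CC(=O)c1c(O)c(OC)c(OCc2ccccc2)c(OC)c1O | intermediate
14 | 7-(benzyloxy)-2-[4,5-bis(benzyloxy)-2-methoxyphenyl]-5-hydroxy-6,8-dimethoxy-4H-chromen-4-one | COc1cc(OCc2ccccc2)c(OCc2ccccc2)cc1-c1cc(=O)c2c(O)c(OC)c(OCc3ccccc3)c(OC)c2o1 | intermediate
15 | 5,7-bis(benzyloxy)-2-[4,5-bis(benzyloxy)-2-methoxyphenyl]-6,8-dimethoxy-4H-chromen-4-one | COc1cc(OCc2ccccc2)c(OCc2ccccc2)cc1-c1cc(=O)c2c(OCc3ccccc3)c(OC)c(OCc3ccccc3)c(OC)c2o1 | intermediate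
16 | {5,7-bis(benzyloxy)-2-[4,5-bis(benzyloxy)-2-methoxyphenyl]-6,8-dimethoxy-4-oxo-4H-chromen-3-yl}lithium (not isolated) | COc1cc(OCc2ccccc2)c(OCc2ccccc2)cc1-c1oc2c(OC)c(OCc3ccccc3)c(OC)c(OCc3ccccc3)c2c(=O)c1[Li] | intermediate
17 | dimethyl {5,7-bis(benzyloxy)-2-[4,5-bis(benzyloxy)-2-methoxyphenyl]-6,8-dimethoxy-4-oxo-4H-chromen-3-yl}boronate (not isolated) | COc1cc(OCc2ccccc2)c(OCc2ccccc2)cc1-c1oc2c(OC)c(OCc3ccccc3)c(OC)c(OCc3ccccc3)c2c(=O)c1B(OC)OC | intermediate
18 | 5,7-bis(benzyloxy)-2-[4,5-bis(benzyloxy)-2-methoxyphenyl]-3-hydroxy-6,8-dimethoxy-4H-chromen-4-one | COc1cc(OCc2ccccc2)c(OCc2ccccc2)cc1-c1oc2c(OC)c(OCc3ccccc3)c(OC)c(OCc3ccccc3)c2c(=O)c1O | intermediate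
19 | 5,7-bis(benzyloxy)-2-[4,5-bis(benzyloxy)-2-methoxyphenyl]-3,6,8-trimethoxy-4H-chromen-4-one | COc1cc(OCc2ccccc2)c(OCc2ccccc2)cc1-c1oc2c(OC)c(OCc3ccccc3)c(OC)c(OCc3ccccc3)c2c(=O)c1OC | intermediate
20 | 5,7-dihydroxy-2-(4,5-dihydroxy-2-methoxyphenyl)-3,6,8-trimethoxy-4H-chromen-4-one | COc1cc(O)c(O)cc1-c1oc2c(OC)c(O)c(OC)c(O)c2c(=O)c1OC | target

**Summary**

Total step count: 14 (steps 1–4 for the ring-A aldehyde, steps 5–9 for the ring-B ylide, steps 10–14 after convergence).
Longest linear sequence: 10 steps (steps 5–14, from 7).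

**Steps most likely to fail**

Step 10. The acyl rhodium species may lose carbon monoxide before the carbene arrives, or the carbene may insert into a free phenolic O–H instead of accepting the acyl group. Either process would consume the two fragments without forming C3–C4. In that case ring C would be assembled through C2–C3 by enolate acylation. The fallback sets out from resorcinol 4, which is C-acetylated at its only free ring position (Ac2O, BF3·OEt2, then K2CO3/MeOH to cleave any O-acetate) to give 1-[4-(benzyloxy)-2,6-dihydroxy-3,5-dimethoxyphenyl]ethan-1-one F1. Its polyanion (LiHMDS, 4 equiv, THF, −78 °C) is acylated on carbon by acid chloride 11 to give diketone 13, this time isolated. Cyclodehydration with TsOH in toluene at 80 °C then returns to the route at 14.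

Step 12. The 3-lithiated chromone may open by β-elimination of the ring-A phenoxide before the borate traps it, or deprotonation next to the hindered 2-aryl group may be incomplete. The alternative transfers electrophilic oxygen to the C2=C3 bond instead of metalating it. It sets out from 15, which is epoxidised with dimethyldioxirane (acetone/CH2Cl2, 0 °C to rt) to racemic 5,7-bis(benzyloxy)-2-[4,5-bis(benzyloxy)-2-methoxyphenyl]-2,3-epoxy-6,8-dimethoxy-2,3-dihydro-4H-chromen-4-one F2. Catalytic TsOH in CH2Cl2 then opens the oxirane and tautomerises the product to flavonol 18, where the route is rejoined.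

Step 3. After the first C–O coupling the phenoxide formed makes the ring more electron-rich, so the second oxidative addition may stall. Hydrodebromination and air oxidation of the resorcinol dianion are further ways to lose material. The alternative makes C–B bonds first and oxidises them under mild, nearly neutral conditions. It sets out from dibromide 3, which undergoes double Miyaura borylation (B2pin2, PdCl2(dppf), KOAc, dioxane, 90 °C) to 2,2'-[5-(benzyloxy)-4,6-dimethoxy-1,3-phenylene]bis(4,4,5,5-tetramethyl-1,3,2-dioxaborolane) F3. Oxidation with H2O2 in buffered THF/H2O at 0 °C then gives resorcinol 4, where the route is rejoined.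

**Further compounds**

F1 | step 10 | 1-[4-(benzyloxy)-2,6-dihydroxy-3,5-dimethoxyphenyl]ethan-1-one | CC(=O)c1c(O)c(OC)c(OCc2ccccc2)c(OC)c1O
F2 | step 12 | racemic 5,7-bis(benzyloxy)-2-[4,5-bis(benzyloxy)-2-methoxyphenyl]-2,3-epoxy-6,8-dimethoxy-2,3-dihydro-4H-chromen-4-one (cis-fused oxirane, both enantiomers, no descriptors given) | COc1cc(OCc2ccccc2)c(OCc2ccccc2)cc1C12OC1C(=O)c1c(OCc3ccccc3)c(OC)c(OCc3ccccc3)c(OC)c1O2
F3 | step 3 | 2,2'-[5-(benzyloxy)-4,6-dimethoxy-1,3-phenylene]bis(4,4,5,5-tetramethyl-1,3,2-dioxaborolane) | COc1c(B2OC(C)(C)C(C)(C)O2)cc(B2OC(C)(C)C(C)(C)O2)c(OC)c1OCc1ccccc1
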